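Numbering: ring A = C2(=C1H2)–C3–C4–C5(Br)–C6(CH3)2–C9; ring B = C9–C10=C11–C12(=C13HBr)–C14–C15.
Cuts, in retrosynthetic order: C10=C11 (from a C10 ketone), C11–C12 of ring B (silyl enol ether carbon onto a C12≡C13–Br bromoalkyne), C9–C15 (acrolein), C6–C9 of ring A (bromonium closure), C3–C4 (dianion alkylation).
Enabling feature: the ring-B bromomethylidene at C12 with bromine cis to C11 is the anti adduct of C11 and H across C12≡C13–Br, and the quaternary C9 lets a C10 ketone enolise only towards C11.
Forward order: ring A is closed first, the quaternary C9 and its two arms follow, ring B is closed by gold, and the C10=C11 alkene is made last.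
Stereochemistry: C5 from a ligand-controlled bromochlorination carried through a stereospecific bromonium cyclisation; C9 from Michael addition trans to the C5 bromine; C12=C13 geometry from anti carboauration and protodeauration.

Key step: step 10

Assumption: the enantiomer of the chiral Schiff-base ligand in step 1 is the one that leads to the (2R)-bromochloride; its mirror image would give the antipodal series.

Step 1
Reactants: 1 3-methylbut-2-en-1-ol
Product: 2 (2R)-2-bromo-3-chloro-3-methylbutan-1-ol
Conditions: NBS, ClTi(OiPr)3, chiral tridentate salicylaldimine (Schiff-base) diol ligand (cat.), hexanes, −20 °C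
Reagents that add atoms: N-bromosuccinimide, O=C1CCC(=O)N1Br; chlorotitanium triisopropoxide, CC(C)O[Ti](Cl)(OC(C)C)OC(C)C
Why: Titanium-mediated catalytic enantioselective bromochlorination of an allylic alcohol, in which the titanium-bound alkoxide is brominated by NBS on the alkene face selected by the chiral ligand and chloride passes from titanium to the tertiary carbon in an anti, Markovnikov sense, sets the secondary C–Br centre (the later C5) as R.

Step 2
Reactants: 2 (2R)-2-bromo-3-chloro-3-methylbutan-1-ol
Product: 3 (2R)-2-bromo-3-chloro-3-methylbutyl trifluoromethanesulfonate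
Conditions: Tf2O, 2,6-lutidine, CH2Cl2, −78 °C; used at once
Reagents that add atoms: trifluoromethanesulfonic anhydride, FC(F)(F)S(=O)(=O)OS(=O)(=O)C(F)(F)F
Why: O-Sulfonylation of the primary alcohol with a hindered pyridine base at low temperature gives the triflate without touching the stereocentre or either halide.

Step 3
Reactants: 3 (2R)-2-bromo-3-chloro-3-methylbutyl trifluoromethanesulfonate; 4 methyl 3-oxobutanoate
Product: 6 methyl (6R)-6-bromo-7-chloro-7-methyl-3-oxooctanoate, via acetoacetate dianion 5 (not isolated)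
Conditions: 4, NaH then n-BuLi, THF, 0 °C; 3, −78 °C; AcOH quench at −78 °C
Reagents that add atoms: none
Why: γ-Alkylation of the acetoacetate dianion, whose terminal carbanion displaces the primary triflate by SN2 at −78 °C faster than it can attack either halide, forms C3–C4 and leaves the bromine-bearing centre untouched, the cold quench keeping the product enolate from displacing bromide.

Step 4
Reactants: 6 methyl (6R)-6-bromo-7-chloro-7-methyl-3-oxooctanoate
Product: 7 methyl (3R)-3-bromo-2,2-dimethyl-6-oxocyclohexane-1-carboxylate (keto/enol mixture; C1 labile)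
Conditions: (CF3)2CHOH, 23 °C
Reagents that add atoms: none
Why: In this bromonium-initiated cation–π cyclisation, started by solvolysis of the vicinal bromochloride, the ionising fluoroalcohol removes the tertiary chloride with anchimeric help from bromine and the enol carbon of the β-keto ester opens the bromonium ion at its tertiary carbon (6-endo, Markovnikov) to close ring A through C6–C9, while the C5–Br bond is never broken so its configuration is carried over and any O-cyclised enol ether can re-ionise in the acidic medium and drain to the C-alkylated product.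

Step 5
Reactants: 7 methyl (3R)-3-bromo-2,2-dimethyl-6-oxocyclohexane-1-carboxylate; 8 prop-2-enal
Product: 9 methyl (1R,3R)-3-bromo-2,2-dimethyl-6-oxo-1-(3-oxopropyl)cyclohexane-1-carboxylate
Conditions: DBU (cat.), MeCN, −20 → 0 °C
Reagents that add atoms: none
Why: Base-catalysed Michael addition of the β-keto ester enolate to acrolein builds the quaternary C9, the enolate half-chair with the C5 bromine equatorial being attacked axially on the face anti to the pseudo-axial C6 methyl and syn to the axial C5–H, so the three-carbon arm (C15–C14–C12) should enter trans to bromine and the ester stay cis to it.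

Step 6
Reactants: 9 methyl (1R,3R)-3-bromo-2,2-dimethyl-6-oxo-1-(3-oxopropyl)cyclohexane-1-carboxylate
Product: 10 methyl (1R,3R)-3-bromo-1-(4,4-dibromobut-3-en-1-yl)-2,2-dimethyl-6-oxocyclohexane-1-carboxylate
Conditions: CBr4, PPh3, CH2Cl2, 0 °C
Reagents that add atoms: tetrabromomethane, BrC(Br)(Br)Br
Why: Ramirez dibromo-olefination (first stage of the Corey–Fuchs sequence) is aldehyde-selective, since Ph3P=CBr2 reacts far faster with the aldehyde than with the hindered ring ketone or the ester, and gives the C12=C13Br2 alkene as a robust alkyne precursor.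

Step 7
Reactants: 10 methyl (1R,3R)-3-bromo-1-(4,4-dibromobut-3-en-1-yl)-2,2-dimethyl-6-oxocyclohexane-1-carboxylate
Product: 12 (1S,3R)-3-bromo-1-(4,4-dibromobut-3-en-1-yl)-1-(1-methoxyethenyl)-2,2-dimethyl-6-methylidenecyclohexane, via methylidene ester 11 (not isolated)
Conditions: Cp2TiMe2 (excess), PhMe, 70 °C, dark
Reagents that add atoms: dimethyltitanocene, C[Ti](C)(C1C=CC=C1)C1C=CC=C1
Why: In this Petasis methylenation the non-basic Cp2Ti=CH2 generated on heating adds to the ring ketone and then to the ester carbonyl, installing the C2 methylidene and turning the ester into a 1-methoxyvinyl group (a masked methyl ketone) without enolisation, retro-Claisen cleavage or loss of either kind of bromide.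

Step 8
Reactants: 12 (1S,3R)-3-bromo-1-(4,4-dibromobut-3-en-1-yl)-1-(1-methoxyethenyl)-2,2-dimethyl-6-methylidenecyclohexane
Product: 14 1-[(1S,3R)-3-bromo-1-(4-bromobut-3-yn-1-yl)-2,2-dimethyl-6-methylidenecyclohexyl]ethan-1-one, via bromoalkyne enol ether 13 (not isolated)
Conditions: NaN(SiMe3)2, THF, −78 °C; then 1 M aq. HCl, THF, 0 °C
Reagents that add atoms: water, O
Why: Anti-dehydrobromination of the 1,1-dibromoalkene by the amide base stops at the 1-bromoalkyne at −78 °C because the masked ketone offers no other acidic C–H, and the acidic work-up then hydrolyses the methyl enol ether to the methyl ketone much faster than acid can isomerise the methylidene.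

Step 9
Reactants: 14 1-[(1S,3R)-3-bromo-1-(4-bromobut-3-yn-1-yl)-2,2-dimethyl-6-methylidenecyclohexyl]ethan-1-one
Product: 15 tert-butyl({1-[(1S,3R)-3-bromo-1-(4-bromobut-3-yn-1-yl)-2,2-dimethyl-6-methylidenecyclohexyl]ethenyl}oxy)dimethylsilane
Conditions: TBSOTf, Et3N, CH2Cl2, 0 °C
Reagents that add atoms: tert-butyldimethylsilyl trifluoromethanesulfonate, CC(C)(C)[Si](C)(C)OS(=O)(=O)C(F)(F)F
Why: Soft enolisation and O-silylation with a silyl triflate and an amine base form the terminal C10=C11 silyl enol ether regiospecifically, because the quaternary C9 leaves the methyl group as the only enolisable position and no strong base touches the bromoalkyne.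

Step 10
Reactants: 15 tert-butyl({1-[(1S,3R)-3-bromo-1-(4-bromobut-3-yn-1-yl)-2,2-dimethyl-6-methylidenecyclohexyl]ethenyl}oxy)dimethylsilane
Product: 16 (3Z,6S,8R)-8-bromo-3-(bromomethylidene)-7,7-dimethyl-11-methylidenespiro[5.5]undecan-1-one
Conditions: Ph3PAuNTf2 (5 mol%), CH2Cl2/MeOH (10:1), 23–40 °C
Reagents that add atoms: none
Why: Cationic monovalent gold binds the bromoalkyne, C11 of the silyl enol ether attacks the internal carbon C12 on the face opposite the metal, and methanol takes the silyl group from the oxocarbenium ion and then protonates the C13–Au bond with retention. The closest known reaction type is the gold-catalysed Conia-ene-type carbocyclisation of silyl enol ethers onto tethered alkynes, established for exo-dig closures and for 1-haloalkynes. Ring B closes by a 6-exo-dig attack that forms C11–C12, the chain being held by the quaternary C9. No stereocentre is created; the C12=C13 geometry is dictated by the anti addition, which leaves hydrogen trans and bromine cis to C11. The step needs exo attack at C12 rather than endo attack at C13 or a 1,2-bromine shift to a gold vinylidene, and it needs the enol ether, not the C2 methylidene, to act as the π-nucleophile. The six-membered exo transition state, the preference of gold-bound haloalkynes for attack at the carbon remote from the halogen, the weakly coordinating NTf2 counter-ion and the much higher nucleophilicity of the silyl enol ether should secure this, and the enol ether can only be the C10=C11 regioisomer because C9 is quaternary.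

Step 11
Reactants: 16 (3Z,6S,8R)-8-bromo-3-(bromomethylidene)-7,7-dimethyl-11-methylidenespiro[5.5]undecan-1-one
Product: 17 (3Z,6S,8R)-8-bromo-3-(bromomethylidene)-7,7-dimethyl-11-methylidenespiro[5.5]undecan-1-ol (C1 epimers)
Conditions: NaBH4, CeCl3·7H2O, MeOH, −20 °C
Reagents that add atoms: none
Why: Luche-type 1,2-reduction with cerium-activated borohydride should reduce the hindered C10 ketone under conditions too mild to shift the β,γ-alkene into conjugation, and the new carbinol centre is left uncontrolled because it is removed in the next step.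

Step 12
Reactants: 17 (3Z,6S,8R)-8-bromo-3-(bromomethylidene)-7,7-dimethyl-11-methylidenespiro[5.5]undecan-1-ol
Product: 19 (3Z,6S,8R)-8-bromo-3-(bromomethylidene)-7,7-dimethyl-11-methylidenespiro[5.5]undec-1-ene, via sulfamate ester 18 (not isolated)
Conditions: Burgess reagent (MeO2C–N(−)–SO2–NEt3(+)), PhMe, 23 → 70 °C
Reagents that add atoms: none
Why: In this Burgess dehydration the alcohol is converted into its N-(methoxycarbonyl)sulfamate, which on warming loses the sulfamate together with a syn allylic C11 hydrogen (C9 carries none, and both carbinol epimers have a syn C11–H) to give the conjugated C10=C11–C12=C13 diene without acid that could ionise the neopentyl centre or move the methylidene.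

Compound list
1 | 3-methylbut-2-en-1-ol (prenol) | CC(C)=CCO | starting material
2 | (2R)-2-bromo-3-chloro-3-methylbutan-1-ol | OC[C@@H](Br)C(C)(C)Cl | intermediate
3 | (2R)-2-bromo-3-chloro-3-methylbutyl trifluoromethanesulfonate | O=S(=O)(OC[C@@H](Br)C(C)(C)Cl)C(F)(F)F | intermediate
4 | methyl 3-oxobutanoate (methyl acetoacetate) | COC(=O)CC(C)=O | starting material
5 | sodium lithium dianion of methyl acetoacetate | COC(=O)[CH-]C(=O)[CH2-].[Na+].[Li+] | intermediate
6 | methyl (6R)-6-bromo-7-chloro-7-methyl-3-oxooctanoate | COC(=O)CC(=O)CC[C@@H](Br)C(C)(C)Cl | intermediate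
7 | methyl (3R)-3-bromo-2,2-dimethyl-6-oxocyclohexane-1-carboxylate | COC(=O)C1C(=O)CC[C@@H](Br)C1(C)C | intermediate
8 | prop-2-enal (acrolein) | C=CC=O | starting material
9 | methyl (1R,3R)-3-bromo-2,2-dimethyl-6-oxo-1-(3-oxopropyl)cyclohexane-1-carboxylate | O=C1CC[C@@H](Br)C(C)(C)[C@@]1(CCC=O)C(=O)OC | intermediate
10 | methyl (1R,3R)-3-bromo-1-(4,4-dibromobut-3-en-1-yl)-2,2-dimethyl-6-oxocyclohexane-1-carboxylate | O=C1CC[C@@H](Br)C(C)(C)[C@@]1(CCC=C(Br)Br)C(=O)OC | intermediate
11 | methyl (1S,3R)-3-bromo-1-(4,4-dibromobut-3-en-1-yl)-2,2-dimethyl-6-methylidenecyclohexane-1-carboxylate | C=C1CC[C@@H](Br)C(C)(C)[C@@]1(CCC=C(Br)Br)C(=O)OC | intermediate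
12 | (1S,3R)-3-bromo-1-(4,4-dibromobut-3-en-1-yl)-1-(1-methoxyethenyl)-2,2-dimethyl-6-methylidenecyclohexane | C=C1CC[C@@H](Br)C(C)(C)[C@@]1(CCC=C(Br)Br)C(=C)OC | intermediate
13 | (1S,3R)-3-bromo-1-(4-bromobut-3-yn-1-yl)-1-(1-methoxyethenyl)-2,2-dimethyl-6-methylidenecyclohexane | C=C1CC[C@@H](Br)C(C)(C)[C@@]1(CCC#CBr)C(=C)OC | intermediate
14 | 1-[(1S,3R)-3-bromo-1-(4-bromobut-3-yn-1-yl)-2,2-dimethyl-6-methylidenecyclohexyl]ethan-1-one | C=C1CC[C@@H](Br)C(C)(C)[C@@]1(CCC#CBr)C(C)=O | intermediate
15 | tert-butyl({1-[(1S,3R)-3-bromo-1-(4-bromobut-3-yn-1-yl)-2,2-dimethyl-6-methylidenecyclohexyl]ethenyl}oxy)dimethylsilane | C=C1CC[C@@H](Br)C(C)(C)[C@@]1(CCC#CBr)C(=C)O[Si](C)(C)C(C)(C)C | intermediate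
16 | (3Z,6S,8R)-8-bromo-3-(bromomethylidene)-7,7-dimethyl-11-methylidenespiro[5.5]undecan-1-one | C=C1CC[C@@H](Br)C(C)(C)[C@@]12C(=O)C/C(=C\Br)CC2 | intermediate
17 | (3Z,6S,8R)-8-bromo-3-(bromomethylidene)-7,7-dimethyl-11-methylidenespiro[5.5]undecan-1-ol (C1 epimers) | C=C1CC[C@@H](Br)C(C)(C)[C@@]12C(O)C/C(=C\Br)CC2 | intermediate
18 | triethylammonium salt of the C1 N-(methoxycarbonyl)sulfamate ester of 17 | C=C1CC[C@@H](Br)C(C)(C)[C@@]12C(OS(=O)(=O)[N-]C(=O)OC)C/C(=C\Br)CC2.CC[NH+](CC)CC | intermediate
19 | (3Z,6S,8R)-8-bromo-3-(bromomethylidene)-7,7-dimethyl-11-methylidenespiro[5.5]undec-1-ene | C=C1CC[C@@H](Br)C(C)(C)[C@@]12C=C/C(=C\Br)CC2 | target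

Total step count: 12. Longest linear sequence: 12 steps (1 → 19); 4 and 8 enter at steps 3 and 5.

Steps most likely to fail

Step 4. The bromonium ion may be captured by the ketone oxygen instead of the enol carbon, or the largely ketonic substrate may be too weak a π-nucleophile, so that ionisation reverses or elimination takes over.

Step 7. The titanium carbene may methylenate the ring ketone but fail to add to the carbonyl of the neopentyl-type ester, so that the reaction stops halfway. The fallback sets out from 11, which is then isolated, and returns at 14 by redox and Grignard chemistry. Reduction with iBu2AlH would give [(1S,3R)-3-bromo-1-(4,4-dibromobut-3-en-1-yl)-2,2-dimethyl-6-methylidenecyclohexyl]methanol F1. Dess–Martin oxidation gives (1S,3R)-3-bromo-1-(4,4-dibromobut-3-en-1-yl)-2,2-dimethyl-6-methylidenecyclohexane-1-carbaldehyde F2, and MeMgBr adds to it to give 1-[(1S,3R)-3-bromo-1-(4,4-dibromobut-3-en-1-yl)-2,2-dimethyl-6-methylidenecyclohexyl]ethan-1-ol F3. NaN(SiMe3)2 (two equivalents, the first parking the hydroxyl as its alkoxide) eliminates HBr to 1-[(1S,3R)-3-bromo-1-(4-bromobut-3-yn-1-yl)-2,2-dimethyl-6-methylidenecyclohexyl]ethan-1-ol F4, and a second Dess–Martin oxidation gives 14.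

Step 10. The 6-exo closure may be outrun by protodesilylation of the enol ether or by migration of bromine at the gold-activated alkyne, and endo attack or participation of the C2 methylidene would erode the regiocontrol. The fallback uses no π-acid: ring B is made by aldol spiroannulation and the bromine is brought in by olefination. It sets out from 7 and returns at 19.
- Michael addition of 7 to but-3-en-2-one (DBU cat.) would give methyl (1R,3R)-3-bromo-2,2-dimethyl-6-oxo-1-(3-oxobutyl)cyclohexane-1-carboxylate F5.
- Excess iBu2AlH reduces all three carbonyls to (2S,4R)-4-bromo-2-(3-hydroxybutyl)-2-(hydroxymethyl)-3,3-dimethylcyclohexan-1-ol F6, and Dess–Martin oxidation gives (1S,3R)-3-bromo-2,2-dimethyl-6-oxo-1-(3-oxobutyl)cyclohexane-1-carbaldehyde F7.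
- Pyrrolidinium acetate closes ring B by aldol condensation of the methyl ketone onto the non-enolisable aldehyde, giving (6R,8R)-8-bromo-7,7-dimethylspiro[5.5]undec-1-ene-3,11-dione F8.
- Wittig bromomethylenation (Ph3P=CHBr from [Ph3PCH2Br]Br and NaN(SiMe3)2) at the more accessible enone carbonyl gives, after separation of the geometric isomers, (3Z,6R,8R)-8-bromo-3-(bromomethylidene)-7,7-dimethylspiro[5.5]undec-1-en-11-one F9.
- Takai–Lombardo methylenation (Zn, CH2Br2, TiCl4) of the remaining ring-A ketone gives 19.

This fallback gives up the mechanistic control of the C12=C13 geometry.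

Further compounds
F1 | step 7 | [(1S,3R)-3-bromo-1-(4,4-dibromobut-3-en-1-yl)-2,2-dimethyl-6-methylidenecyclohexyl]methanol | C=C1CC[C@@H](Br)C(C)(C)[C@@]1(CCC=C(Br)Br)CO
F2 | step 7 | (1S,3R)-3-bromo-1-(4,4-dibromobut-3-en-1-yl)-2,2-dimethyl-6-methylidenecyclohexane-1-carbaldehyde | C=C1CC[C@@H](Br)C(C)(C)[C@@]1(CCC=C(Br)Br)C=O
F3 | step 7 | 1-[(1S,3R)-3-bromo-1-(4,4-dibromobut-3-en-1-yl)-2,2-dimethyl-6-methylidenecyclohexyl]ethan-1-ol (carbinol epimers) | C=C1CC[C@@H](Br)C(C)(C)[C@@]1(CCC=C(Br)Br)C(C)O
F4 | step 7 | 1-[(1S,3R)-3-bromo-1-(4-bromobut-3-yn-1-yl)-2,2-dimethyl-6-methylidenecyclohexyl]ethan-1-ol (carbinol epimers) | C=C1CC[C@@H](Br)C(C)(C)[C@@]1(CCC#CBr)C(C)O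
F5 | step 10 | methyl (1R,3R)-3-bromo-2,2-dimethyl-6-oxo-1-(3-oxobutyl)cyclohexane-1-carboxylate | O=C1CC[C@@H](Br)C(C)(C)[C@@]1(CCC(C)=O)C(=O)OC
F6 | step 10 | (2S,4R)-4-bromo-2-(3-hydroxybutyl)-2-(hydroxymethyl)-3,3-dimethylcyclohexan-1-ol (carbinol epimers) | OC1CC[C@@H](Br)C(C)(C)[C@@]1(CCC(C)O)CO
F7 | step 10 | (1S,3R)-3-bromo-2,2-dimethyl-6-oxo-1-(3-oxobutyl)cyclohexane-1-carbaldehyde | O=C1CC[C@@H](Br)C(C)(C)[C@@]1(CCC(C)=O)C=O
F8 | step 10 | (6R,8R)-8-bromo-7,7-dimethylspiro[5.5]undec-1-ene-3,11-dione | O=C1CC[C@@H](Br)C(C)(C)[C@@]12C=CC(=O)CC2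
F9 | step 10 | (3Z,6R,8R)-8-bromo-3-(bromomethylidene)-7,7-dimethylspiro[5.5]undec-1-en-11-one | O=C1CC[C@@H](Br)C(C)(C)[C@@]12C=C/C(=C\Br)CC2
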